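**Plan**

- Retrosynthesis: after removal of nine benzyl ethers, ring F (the lower pyran) is cut at O1–C2 and C4a–C4 in one stroke. This gives 3-(benzyloxy)phenol (ring D with its oxygen) and an aryl trans-epoxy aldehyde that carries C2–C3–C4 on ring E. The epoxy aldehyde goes back to an (E)-allylic alcohol, its aryl–CH= bond to a Suzuki coupling, and the interflavanyl C4(ring C)–C2'(ring E) bond to a Friedel–Crafts alkylation.
- Enabling feature: in ring F, O1 and C4a are a phenolic oxygen and its ortho carbon on resorcinol ring D (a 1,3-C,O-dinucleophile). C4 (carbinol) and C2 (benzylic ether carbon) flank the C3 carbinol, which is the pattern left when the aldehyde carbon and the benzylic carbon of a 2,3-epoxy aldehyde each accept one nucleophile.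
- Forward order: rings A, C and B come intact from (+)-dihydrorobinetin. Ring E is attached to C4 while ring D, the usual nucleophilic ring of a flavan, does not yet exist. The three-carbon chain is then added to ring E, rings F and D are joined last in one annulation, and global hydrogenolysis ends the route.
- Stereochemistry: upper C2/C3 come from the chiral pool and upper C4 from attack anti to the C3 oxygen (3,4-trans). Lower C3 and C2 come from a Sharpless epoxide (C2 by inversion in the ring closure), and lower C4 from Felkin–Anh addition to the epoxy aldehyde (3,4-cis).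

Key step: step 11

Assumption (chemistry): (+)-(2R,3R)-dihydrorobinetin is taken as a purchasable chiral-pool flavanonol, and rotation about the hindered C4–aryl bond is taken as fast enough that no atropisomer needs to be specified.

Abbreviations: Bn = benzyl; U = (2R,3S,4S)-3,7-bis(benzyloxy)-2-[3,4,5-tris(benzyloxy)phenyl]chroman-4-yl.

**Route**

Step 1
Reactants: 1 (+)-dihydrorobinetin [(2R,3R)-3,7-dihydroxy-2-(3,4,5-trihydroxyphenyl)chroman-4-one]
Product: 2 (2R,3R)-7-(benzyloxy)-3-hydroxy-2-[3,4,5-tris(benzyloxy)phenyl]chroman-4-one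
Conditions: BnBr (4.4 equiv), K2CO3, DMF, rt, argon
Reagents that add atoms: benzyl bromide, BrCc1ccccc1
Why: Williamson etherification, in which the four phenols are far more acidic than the C3 carbinol and are benzylated selectively under mild carbonate conditions at room temperature, which should leave the chiral-pool C2 and C3 centres untouched.

Step 2
Reactants: 2 tetra-O-benzyl dihydrorobinetin
Product: 3 (2R,3S,4R)-7-(benzyloxy)-2-[3,4,5-tris(benzyloxy)phenyl]chromane-3,4-diol
Conditions: NaBH4, THF/EtOH, 0 °C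
Reagents that add atoms: none
Why: Borohydride reduction of the aryl ketone, in which axial hydride delivery to the half-chair with equatorial 2-aryl and 3-hydroxyl groups should give mainly the 3,4-trans diol (4R), and the C4 configuration is in any case erased when this carbinol is ionised in step 5.

Step 3
Reactants: 4 5-bromo-1,2,3-trimethoxybenzene
Product: 5 5-bromobenzene-1,2,3-triol
Conditions: BBr3, CH2Cl2, −78 °C → rt; then H2O
Reagents that add atoms: none
Why: Lewis-acid ether cleavage with BBr3 exchanges the three methyl ethers, which could not be removed at the end without destroying a flavan-3,4-diol, for free phenols and leaves the aryl bromide intact.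

Step 4
Reactants: 5 5-bromobenzene-1,2,3-triol
Product: 6 5-bromo-1,2,3-tris(benzyloxy)benzene
Conditions: BnBr (3.5 equiv), K2CO3, DMF, 60 °C, argon
Reagents that add atoms: benzyl bromide, BrCc1ccccc1
Why: Williamson etherification of the three phenols gives a symmetric arene whose only two free ring positions are equivalent and each ortho and para to a benzyloxy group.

Step 5
Reactants: 3 flavan-3,4-diol; 6 aryl bromide (4 equiv, excess recovered)
Product: 7 (2R,3S,4S)-7-(benzyloxy)-4-[6-bromo-2,3,4-tris(benzyloxy)phenyl]-2-[3,4,5-tris(benzyloxy)phenyl]chroman-3-ol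
Conditions: Sc(OTf)3 (10 mol %), 4 Å MS, CH2Cl2, −20 → 0 °C, slow addition of 3 to 6
Reagents that add atoms: none
Why: Friedel–Crafts alkylation with loss of water, in which Sc(OTf)3 ionises the C4 carbinol (benzylic and para to the 7-benzyloxy group) and the excess arene captures the cation at its only free, symmetry-equivalent position, approaching the half-chair anti to the C3 oxygen to give the 3,4-trans (4S) product as is usual for 2,3-trans flavan-4-yl cations.

Step 6
Reactants: 7 4-arylflavan-3-ol
Product: 8 (2R,3S,4S)-3,7-bis(benzyloxy)-4-[6-bromo-2,3,4-tris(benzyloxy)phenyl]-2-[3,4,5-tris(benzyloxy)phenyl]chromane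
Conditions: NaH, BnBr, Bu4NI (cat.), DMF, 0 °C → rt
Reagents that add atoms: benzyl bromide, BrCc1ccccc1
Why: Williamson etherification of the secondary C3 alkoxide protects the only free hydroxyl against the later oxidation and titanium chemistry with a group that leaves in the final hydrogenolysis.

Step 7
Reactants: 8 aryl bromide; 9 (E)-tert-butyldimethyl{[3-(4,4,5,5-tetramethyl-1,3,2-dioxaborolan-2-yl)prop-2-en-1-yl]oxy}silane
Product: 10 (E)-tert-butyl({3-[3,4,5-tris(benzyloxy)-2-U-phenyl]prop-2-en-1-yl}oxy)dimethylsilane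
Conditions: Pd(OAc)2 (5 mol %), SPhos (10 mol %), K3PO4, toluene/H2O, 90 °C
Reagents that add atoms: none
Why: Suzuki–Miyaura coupling, in which the biaryl dialkylphosphine ligand allows oxidative addition of the electron-rich, ortho-substituted aryl bromide to zerovalent palladium and the alkenyl boronate is transferred with retention of its (E) geometry.

Step 8
Reactants: 10 allylic silyl ether
Product: 11 (E)-3-[3,4,5-tris(benzyloxy)-2-U-phenyl]prop-2-en-1-ol
Conditions: TBAF, THF, 0 °C → rt
Reagents that add atoms: none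
Why: Fluoride-mediated cleavage of the primary silyl ether frees the allylic alcohol needed to direct the epoxidation while all benzyl ethers stay in place.

Step 9
Reactants: 11 (E)-allylic alcohol
Product: 12 {(2S,3S)-3-[3,4,5-tris(benzyloxy)-2-U-phenyl]oxiran-2-yl}methanol
Conditions: Ti(OiPr)4 (10 mol %), L-(+)-diisopropyl tartrate (12 mol %), t-BuOOH (2 equiv, decane), 4 Å MS, CH2Cl2, −20 °C
Reagents that add atoms: tert-butyl hydroperoxide, CC(C)(C)OO
Why: Sharpless asymmetric epoxidation, in which the L-(+)-tartrate catalyst delivers oxygen to the face of an (E)-3-aryl allylic alcohol that gives the (2S,3S)-trans-epoxy alcohol under reagent control that should override the remote upper stereocentres, while the flanked 4-benzyloxy group is twisted out of conjugation so that the aryl epoxide should survive the catalytic conditions.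

Step 10
Reactants: 12 epoxy alcohol
Product: 13 (2R,3S)-3-[3,4,5-tris(benzyloxy)-2-U-phenyl]oxirane-2-carbaldehyde
Conditions: Dess–Martin periodinane, pyridine, CH2Cl2, 0 °C; used directly
Reagents that add atoms: none
Why: Dess–Martin oxidation under pyridine buffer converts the primary alcohol into the aldehyde without acid or enolising base, so the epoxide and its α-stereocentre (now formally R by a change of priorities only) are kept.

Step 11
Reactants: 13 epoxy aldehyde; 14 3-(benzyloxy)phenol
Product: 17 (2R,3S,4S)-7-(benzyloxy)-2-[3,4,5-tris(benzyloxy)-2-U-phenyl]chromane-3,4-diol, via titanium phenolate 15 (not isolated), via anti epoxy carbinol 16 (not isolated)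
Conditions: 14 (2.2 equiv), Ti(OiPr)4 (2.0 equiv), toluene, rt, then azeotropic removal of i-PrOH; 13, CH2Cl2, −20 °C → rt; aq. potassium sodium tartrate
Reagents that add atoms: none
Why: Proposed new method: the aryloxytitanium triisopropoxide 15 binds the aldehyde oxygen of 13 and delivers its ortho carbon through a six-membered metal-templated transition state to the carbonyl carbon (C4a–C4 bond), rearomatisation leaves the titanium salicyl alkoxide of 16, and titanium bridged between this C4 alkoxide and the epoxide oxygen then activates the distal benzylic carbon for attack by the phenolic oxygen (O1–C2 bond). The closest known reaction types are the ortho-specific hydroxyalkylation of magnesium and titanium phenolates by α-oxygenated aldehydes, the Ti(OiPr)4-mediated opening of 2,3-epoxy alcohols at the carbon remote from the carbinol, and the phenol onto aryl-epoxide closure used for flavan-3-ols; their merger on an α,β-epoxy aldehyde acting as a three-carbon 1,3-dielectrophile is the part without precedent. Ring F closes in the 6-endo-tet mode at C2 and not in the 5-exo mode at C3, because C2 is benzylic to the trialkoxyaryl ring E and is the carbon activated in the titanium chelate. C4 is set by Felkin–Anh (Cornforth) attack anti to the epoxide C–O bond under the weakly Lewis acidic, non-chelating titanium phenolate, which gives the 3,4-anti carbinol 16 and hence the 3,4-cis diol; C3 is carried unchanged from the Sharpless epoxide; C2 arises by inversion at the benzylic epoxide carbon, and even a looser, cation-like opening should converge on the same 2,3-trans ring with the aryl group equatorial. The step needs C- over O-alkylation and ortho over para attack (titanium template), C6 over C2 of the phenol (C2 is flanked by two oxygens and C6 is para to the benzyloxy donor), and aldehyde addition before epoxide opening (the aldehyde is by far the better electrophile at −20 °C). The cis-diol is held as a five-membered titanium diolate until work-up, which should shield the 7-benzyloxy-activated C4 carbinol from ionisation.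

Step 12
Reactants: 17 nona-O-benzyl biflavonoid
Product: 18 (2R,3S,4S)-2-{3,4,5-trihydroxy-2-[(2R,3S,4S)-3,7-dihydroxy-2-(3,4,5-trihydroxyphenyl)chroman-4-yl]phenyl}chromane-3,4,7-triol (CNP0205451.3)
Conditions: H2 (1 atm), Pd(OH)2/C, THF/EtOAc, rt
Reagents that add atoms: none
Why: Hydrogenolysis of the nine benzyl ethers over Pd(OH)2 on carbon under neutral aprotic conditions, in which secondary benzylic carbinols para to a phenol normally survive when acid is excluded, no stereocentre is touched and the 5-deoxy flavan-3,4-diol is of the isolable type.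

**Compound list**

1 | (+)-dihydrorobinetin, (2R,3R)-3,7-dihydroxy-2-(3,4,5-trihydroxyphenyl)chroman-4-one | Oc1ccc2c(c1)O[C@H](c1cc(O)c(O)c(O)c1)[C@@H](O)C2=O | starting material
2 | (2R,3R)-7-(benzyloxy)-3-hydroxy-2-[3,4,5-tris(benzyloxy)phenyl]chroman-4-one | C(c1ccccc1)Oc1ccc2c(c1)O[C@H](c1cc(OCc3ccccc3)c(OCc3ccccc3)c(OCc3ccccc3)c1)[C@@H](O)C2=O | intermediate
3 | (2R,3S,4R)-7-(benzyloxy)-2-[3,4,5-tris(benzyloxy)phenyl]chromane-3,4-diol (2,3-trans-3,4-trans) | C(c1ccccc1)Oc1ccc2c(c1)O[C@H](c1cc(OCc3ccccc3)c(OCc3ccccc3)c(OCc3ccccc3)c1)[C@@H](O)[C@@H]2O | intermediate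
4 | 5-bromo-1,2,3-trimethoxybenzene | COc1cc(Br)cc(OC)c1OC | starting material
5 | 5-bromobenzene-1,2,3-triol | Oc1cc(Br)cc(O)c1O | intermediate
6 | 5-bromo-1,2,3-tris(benzyloxy)benzene | Brc1cc(OCc2ccccc2)c(OCc2ccccc2)c(OCc2ccccc2)c1 | intermediate
7 | (2R,3S,4S)-7-(benzyloxy)-4-[6-bromo-2,3,4-tris(benzyloxy)phenyl]-2-[3,4,5-tris(benzyloxy)phenyl]chroman-3-ol (all-trans, 4α-aryl) | C(c1ccccc1)Oc1ccc2c(c1)O[C@H](c1cc(OCc3ccccc3)c(OCc3ccccc3)c(OCc3ccccc3)c1)[C@@H](O)[C@@H]2c1c(Br)cc(OCc2ccccc2)c(OCc2ccccc2)c1OCc1ccccc1 | intermediate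
8 | (2R,3S,4S)-3,7-bis(benzyloxy)-4-[6-bromo-2,3,4-tris(benzyloxy)phenyl]-2-[3,4,5-tris(benzyloxy)phenyl]chromane | C(c1ccccc1)Oc1ccc2c(c1)O[C@H](c1cc(OCc3ccccc3)c(OCc3ccccc3)c(OCc3ccccc3)c1)[C@@H](OCc1ccccc1)[C@@H]2c1c(Br)cc(OCc2ccccc2)c(OCc2ccccc2)c1OCc1ccccc1 | intermediate
9 | (E)-tert-butyldimethyl{[3-(4,4,5,5-tetramethyl-1,3,2-dioxaborolan-2-yl)prop-2-en-1-yl]oxy}silane | CC(C)(C)[Si](C)(C)OC/C=C/B1OC(C)(C)C(C)(C)O1 | starting material
10 | (E)-tert-butyl({3-[3,4,5-tris(benzyloxy)-2-U-phenyl]prop-2-en-1-yl}oxy)dimethylsilane | C(c1ccccc1)Oc1ccc2c(c1)O[C@H](c1cc(OCc3ccccc3)c(OCc3ccccc3)c(OCc3ccccc3)c1)[C@@H](OCc1ccccc1)[C@@H]2c1c(/C=C/CO[Si](C)(C)C(C)(C)C)cc(OCc2ccccc2)c(OCc2ccccc2)c1OCc1ccccc1 | intermediate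
11 | (E)-3-[3,4,5-tris(benzyloxy)-2-U-phenyl]prop-2-en-1-ol | C(c1ccccc1)Oc1ccc2c(c1)O[C@H](c1cc(OCc3ccccc3)c(OCc3ccccc3)c(OCc3ccccc3)c1)[C@@H](OCc1ccccc1)[C@@H]2c1c(/C=C/CO)cc(OCc2ccccc2)c(OCc2ccccc2)c1OCc1ccccc1 | intermediate
12 | {(2S,3S)-3-[3,4,5-tris(benzyloxy)-2-U-phenyl]oxiran-2-yl}methanol | C(c1ccccc1)Oc1ccc2c(c1)O[C@H](c1cc(OCc3ccccc3)c(OCc3ccccc3)c(OCc3ccccc3)c1)[C@@H](OCc1ccccc1)[C@@H]2c1c([C@@H]2O[C@H]2CO)cc(OCc2ccccc2)c(OCc2ccccc2)c1OCc1ccccc1 | intermediate
13 | (2R,3S)-3-[3,4,5-tris(benzyloxy)-2-U-phenyl]oxirane-2-carbaldehyde | C(c1ccccc1)Oc1ccc2c(c1)O[C@H](c1cc(OCc3ccccc3)c(OCc3ccccc3)c(OCc3ccccc3)c1)[C@@H](OCc1ccccc1)[C@@H]2c1c([C@@H]2O[C@H]2C=O)cc(OCc2ccccc2)c(OCc2ccccc2)c1OCc1ccccc1 | intermediate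
14 | 3-(benzyloxy)phenol | Oc1cccc(OCc2ccccc2)c1 | starting material
15 | [3-(benzyloxy)phenoxy]titanium triisopropoxide (formed in the flask, not isolated) | CC(C)O[Ti](OC(C)C)(OC(C)C)Oc1cccc(OCc2ccccc2)c1 | intermediate
16 | (S)-[4-(benzyloxy)-2-hydroxyphenyl]{(2S,3S)-3-[3,4,5-tris(benzyloxy)-2-U-phenyl]oxiran-2-yl}methanol (3,4-anti; present as its titanium alkoxide, not isolated) | C(c1ccccc1)Oc1ccc2c(c1)O[C@H](c1cc(OCc3ccccc3)c(OCc3ccccc3)c(OCc3ccccc3)c1)[C@@H](OCc1ccccc1)[C@@H]2c1c([C@@H]2O[C@H]2[C@@H](O)c2ccc(OCc3ccccc3)cc2O)cc(OCc2ccccc2)c(OCc2ccccc2)c1OCc1ccccc1 | intermediate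
17 | (2R,3S,4S)-7-(benzyloxy)-2-[3,4,5-tris(benzyloxy)-2-U-phenyl]chromane-3,4-diol (2,3-trans-3,4-cis) | C(c1ccccc1)Oc1ccc2c(c1)O[C@H](c1cc(OCc3ccccc3)c(OCc3ccccc3)c(OCc3ccccc3)c1)[C@@H](OCc1ccccc1)[C@@H]2c1c([C@H]2Oc3cc(OCc4ccccc4)ccc3[C@H](O)[C@@H]2O)cc(OCc2ccccc2)c(OCc2ccccc2)c1OCc1ccccc1 | intermediate
18 | (2R,3S,4S)-2-{3,4,5-trihydroxy-2-[(2R,3S,4S)-3,7-dihydroxy-2-(3,4,5-trihydroxyphenyl)chroman-4-yl]phenyl}chromane-3,4,7-triol | Oc1ccc2c(c1)O[C@H](c1cc(O)c(O)c(O)c1)[C@@H](O)[C@@H]2c1c([C@H]2Oc3cc(O)ccc3[C@H](O)[C@@H]2O)cc(O)c(O)c1O | target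

**Step count**

Total: 12 steps. Longest linear sequence: 10 steps (1, 2, 5, 6, 7, 8, 9, 10, 11, 12); steps 3 and 4 form the side branch that joins at step 5.

**Steps most likely to fail**

Step 11 (proposed new method). The annulation may fail through loss of regiocontrol in the epoxide opening (5-exo closure or capture by isopropoxide), through ionisation of the activated C4 carbinol followed by arylation with the excess phenol, or through poor facial selectivity in the aldehyde addition. The fallback forms the same two bonds by the established phenol–enal chromene synthesis followed by osmylation, and sets out from allylic alcohol 11, so that steps 9 and 10 are not needed. Oxidation of 11 with MnO2 in CH2Cl2 should give (E)-3-[3,4,5-tris(benzyloxy)-2-U-phenyl]prop-2-enal F1. Heating F1 with phenol 14, PhB(OH)2 and catalytic propionic acid in toluene under removal of water should give, by ortho-selective condensation and ring closure with loss of water, (2S)-7-(benzyloxy)-2-[3,4,5-tris(benzyloxy)-2-U-phenyl]-2H-chromene F2 together with its C2 epimer. The epimers are to be separated by chromatography, since the remote upper unit is not expected to bias this closure strongly. Dihydroxylation of F2 with catalytic OsO4 and N-methylmorpholine N-oxide in acetone/water, which on flav-3-enes takes place anti to the 2-aryl group, should give the 2,3-trans-3,4-cis diol and so return to the route at 17.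

Step 5. The coupling may fail through self-condensation of the electrophile through its own ring A, sluggish attack at the doubly flanked arene position, or erosion of the 3,4-trans selectivity. The fallback replaces the benzylated arene by the far more nucleophilic free pyrogallol and sets out from diol 3 and triol 5. With catalytic camphorsulfonic acid in dioxane at room temperature and an excess of 5, capture of the flavan-4-yl cation on carbon with loss of water should give (2R,3S,4S)-7-(benzyloxy)-4-(6-bromo-2,3,4-trihydroxyphenyl)-2-[3,4,5-tris(benzyloxy)phenyl]chroman-3-ol F3; the two free positions of 5 are again equivalent. Exhaustive benzylation of F3 (NaH, BnBr, DMF, argon) etherifies the three phenols and the C3 hydroxyl at once and returns to the route at 8, so that steps 4 and 6 are not needed.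

Step 12. The hydrogenolysis may over-reduce the lower unit (loss of the benzylic C4 hydroxyl through a para-quinone methide once the ring D phenol is free), or the hindered C3 benzyl ether may cleave so slowly that the product degrades. The fallback masks the diol first and sets out from 17. Silylation with TBSOTf and 2,6-lutidine in CH2Cl2 should give the lower 3,4-bis-O-(tert-butyldimethylsilyl) ether of 17 F4. Hydrogenolysis over Pd(OH)2/C in EtOAc/THF should then give the lower 3,4-bis-O-(tert-butyldimethylsilyl) ether of 18 F5, in which the C4–O bond can no longer ionise to a quinone methide. Buffered fluoride (TBAF/AcOH, THF, 0 °C) should release the diol and return to the route at 18.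

**Further compounds**

F1 | step 11 | (E)-3-[3,4,5-tris(benzyloxy)-2-U-phenyl]prop-2-enal | C(c1ccccc1)Oc1ccc2c(c1)O[C@H](c1cc(OCc3ccccc3)c(OCc3ccccc3)c(OCc3ccccc3)c1)[C@@H](OCc1ccccc1)[C@@H]2c1c(/C=C/C=O)cc(OCc2ccccc2)c(OCc2ccccc2)c1OCc1ccccc1
F2 | step 11 | (2S)-7-(benzyloxy)-2-[3,4,5-tris(benzyloxy)-2-U-phenyl]-2H-chromene | C(c1ccccc1)Oc1ccc2c(c1)O[C@H](c1cc(OCc3ccccc3)c(OCc3ccccc3)c(OCc3ccccc3)c1)[C@@H](OCc1ccccc1)[C@@H]2c1c([C@H]2Oc3cc(OCc4ccccc4)ccc3C=C2)cc(OCc2ccccc2)c(OCc2ccccc2)c1OCc1ccccc1
F3 | step 5 | (2R,3S,4S)-7-(benzyloxy)-4-(6-bromo-2,3,4-trihydroxyphenyl)-2-[3,4,5-tris(benzyloxy)phenyl]chroman-3-ol | C(c1ccccc1)Oc1ccc2c(c1)O[C@H](c1cc(OCc3ccccc3)c(OCc3ccccc3)c(OCc3ccccc3)c1)[C@@H](O)[C@@H]2c1c(Br)cc(O)c(O)c1O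
F4 | step 12 | lower 3,4-bis-O-(tert-butyldimethylsilyl) ether of 17 (configuration unchanged) | C(c1ccccc1)Oc1ccc2c(c1)O[C@H](c1cc(OCc3ccccc3)c(OCc3ccccc3)c(OCc3ccccc3)c1)[C@@H](OCc1ccccc1)[C@@H]2c1c([C@H]2Oc3cc(OCc4ccccc4)ccc3[C@H](O[Si](C)(C)C(C)(C)C)[C@@H]2O[Si](C)(C)C(C)(C)C)cc(OCc2ccccc2)c(OCc2ccccc2)c1OCc1ccccc1
F5 | step 12 | lower 3,4-bis-O-(tert-butyldimethylsilyl) ether of 18 (configuration unchanged) | Oc1ccc2c(c1)O[C@H](c1cc(O)c(O)c(O)c1)[C@@H](O)[C@@H]2c1c([C@H]2Oc3cc(O)ccc3[C@H](O[Si](C)(C)C(C)(C)C)[C@@H]2O[Si](C)(C)C(C)(C)C)cc(O)c(O)c1O
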